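**Retrosynthetic overview**
- The last operation closes both rings of the isochromenone from a monocyclic lactol, which is a masked acyclic δ-hydroxy chloromethyl ketone / ynone. Ring A closes first (C5 to C4a, 6-exo-dig Michael). Ring B closes next (C1-OH onto C3=O, loss of water). Acid deprotection follows in the same flask.
- That precursor comes from a δ-lactone acetonide, a dienal (C4–C3 bond, then oxidation) and chloromethyllithium (C5–C6 bond). The lactone ring oxygen is released as the future O2.
- The δ-lactone is only a stereochemical template. Ring-closing metathesis gives the Z-configured C7=C8, and dihydroxylation anti to the C8a alkynyl group sets C7 and C8. C8a comes from (S)-vinyloxirane and an alkynylalane.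
- The dienal comes from anti-crotylboration of acetaldehyde (C5', C6'), cross-metathesis with methacrolein, and Wittig homologation.

Assumption: (S)-2-vinyloxirane (resolved butadiene monoxide) and (+)-Ipc2BOMe are bought as catalogue chemicals; atom labels C1, O2, C3, C4, C4a, C5–C8, C8a and C1'–C7' follow the isochromene numbering of the target.

**Step 1**
Reactants: 1 (S)-2-vinyloxirane; 2 (trimethylsilyl)acetylene
Product: 4 (S)-2-[(trimethylsilyl)ethynyl]but-3-en-1-ol, via diethyl[(trimethylsilyl)ethynyl]alane 3 (not isolated)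
Conditions: 2, n-BuLi, toluene–hexane, 0 °C; Et2AlCl, 0 °C; 1, −30 to 0 °C; 1 M HCl
Reagents that add atoms: none
Why: Alkynylalane epoxide opening (SN2): aluminium activates the oxirane and the alkynyl group attacks the charge-stabilised allylic carbon with inversion, which fixes C8a (the descriptor stays S only because the priorities change).

**Step 2**
Reactants: 4 (S)-2-[(trimethylsilyl)ethynyl]but-3-en-1-ol; 5 methacryloyl chloride
Product: 6 (2S)-2-[(trimethylsilyl)ethynyl]but-3-en-1-yl 2-methylprop-2-enoate
Conditions: Et3N, DMAP (cat.), CH2Cl2, 0 °C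
Reagents that add atoms: none
Why: DMAP-catalysed O-acylation of a primary alcohol, which leaves the stereocentre untouched.

**Step 3**
Reactants: 6 (2S)-2-[(trimethylsilyl)ethynyl]but-3-en-1-yl 2-methylprop-2-enoate
Product: 7 (5S)-3-methyl-5-[(trimethylsilyl)ethynyl]-5,6-dihydro-2H-pyran-2-one
Conditions: second-generation Hoveyda–Grubbs catalyst (5 mol %), 1,4-benzoquinone (10 mol %), toluene (5 mM), 80 °C
Reagents that add atoms: none
Why: Ring-closing metathesis: the ruthenium carbene loads on the monosubstituted vinyl group and closes on the methacrylate, the silyl-capped alkyne on the same carbon cannot be reached, and the six-membered ring forces C6 and C8a cis on the new C7=C8 bond.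

**Step 4**
Reactants: 7 (5S)-3-methyl-5-[(trimethylsilyl)ethynyl]-5,6-dihydro-2H-pyran-2-one
Product: 8 (3R,4R,5S)-3,4-dihydroxy-3-methyl-5-[(trimethylsilyl)ethynyl]oxan-2-one
Conditions: K2OsO2(OH)4 (2 mol %), (DHQD)2PHAL (5 mol %), NMO, acetone–H2O, 0 °C to rt
Reagents that add atoms: N-methylmorpholine N-oxide C[N+]1([O-])CCOCC1; water O
Why: Catalytic syn-dihydroxylation (Upjohn/Sharpless type): osmium adds to the face anti to the C8a alkynyl group, which is also the face the ligand mnemonic predicts, so C7 (R) and C8 (R) are set together, cis to each other and trans to the alkyne.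

**Step 5**
Reactants: 8 (3R,4R,5S)-3,4-dihydroxy-3-methyl-5-[(trimethylsilyl)ethynyl]oxan-2-one
Product: 9 (3aR,7S,7aR)-2,2,3a-trimethyl-7-[(trimethylsilyl)ethynyl]tetrahydro-4H-[1,3]dioxolo[4,5-c]pyran-4-one
Conditions: 2,2-dimethoxypropane, PPTS (cat.), acetone, rt
Reagents that add atoms: 2,2-dimethoxypropane COC(C)(C)OC
Why: Acid-catalysed transketalisation of the cis-diol, which later blocks 5-exo oxa-Michael addition of the C7 hydroxyl to the ynone.

**Step 6**
Reactants: 10 acetaldehyde; 11 trans-2-butene
Product: 14 (2S,3R)-3-methylpent-4-en-2-ol, via (E)-crotyl-B(Ipc)2 12 (not isolated), via homoallyl borinate 13 (not isolated)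
Conditions: 11, KOt-Bu, n-BuLi, THF, −78 to −45 °C; (+)-Ipc2BOMe, −78 °C; BF3·OEt2, then 10, −78 °C; NaOH, H2O2, rt
Reagents that add atoms: none
Why: Brown asymmetric crotylboration through a closed chair transition state: the E-crotyl geometry gives the anti relation and the Ipc groups derived from (−)-α-pinene give C6' (S) and C5' (R).

**Step 7**
Reactants: 14 (2S,3R)-3-methylpent-4-en-2-ol
Product: 15 triethyl{[(2S,3R)-3-methylpent-4-en-2-yl]oxy}silane
Conditions: Et3SiCl, imidazole, CH2Cl2, 0 °C
Reagents that add atoms: chlorotriethylsilane CC[Si](Cl)(CC)CC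
Why: Silyl ether formation removes the only acidic proton of the side chain before the fluoride-catalysed alkynylation and gives a group that falls off in the final acid stage.

**Step 8**
Reactants: 15 triethyl{[(2S,3R)-3-methylpent-4-en-2-yl]oxy}silane; 16 methacrolein
Product: 17 (2E,4R,5S)-2,4-dimethyl-5-(triethylsilyloxy)hex-2-enal
Conditions: 16 (5 equiv), second-generation Hoveyda–Grubbs catalyst (5 mol %), CH2Cl2, 40 °C
Reagents that add atoms: none
Why: Olefin cross-metathesis of a terminal alkene with methacrolein gives the thermodynamically preferred E-trisubstituted enal (C3'=C4') without touching the allylic stereocentre.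

**Step 9**
Reactants: 17 (2E,4R,5S)-2,4-dimethyl-5-(triethylsilyloxy)hex-2-enal; 18 (triphenylphosphoranylidene)acetaldehyde
Product: 19 (2E,4E,6R,7S)-4,6-dimethyl-7-(triethylsilyloxy)octa-2,4-dienal
Conditions: 18 (1.1 equiv), toluene, 80 °C
Reagents that add atoms: none
Why: Wittig two-carbon homologation with a stabilised ylide is E-selective and installs C1'=C2' together with the future C3.

**Step 10**
Reactants: 9 (3aR,7S,7aR)-2,2,3a-trimethyl-7-[(trimethylsilyl)ethynyl]tetrahydro-4H-[1,3]dioxolo[4,5-c]pyran-4-one; 19 (2E,4E,6R,7S)-4,6-dimethyl-7-(triethylsilyloxy)octa-2,4-dienal; 20 chloroiodomethane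
Product: 22 chloromethyl lactol carrying the C3 carbinol side chain (anomers and C3 epimers; in equilibrium with the open δ-hydroxy chloromethyl ketone), via propargylic TMS ether lactone 21 (not isolated)
Conditions: 9 + 19, Bu4N[Ph3SiF2] (10 mol %), THF, −20 to 0 °C; cool to −78 °C, 20 (3 equiv), MeLi·LiBr (2.8 equiv, slow addition); 1 M HCl, 0 °C, 15 min
Reagents that add atoms: none
Why: Fluoride-catalysed alkynylsilane addition to the aldehyde (silyl transfer caps the new alkoxide) is followed by Barbier-type chloromethyllithium addition to the lactone, which has no α-hydrogen and gives a lithium lactolate stable at −78 °C, so only one C5 unit enters; both new stereocentres (C3 carbinol, anomeric C6) are erased later.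

**Step 11**
Reactants: 22 chloromethyl lactol carrying the C3 carbinol side chain
Product: 23 chloromethyl lactol ynone (C3 ketone flanked by the alkyne and the dienyl chain)
Conditions: MnO2 (activated, 15 equiv), CH2Cl2, rt
Reagents that add atoms: none
Why: MnO2 oxidation takes only the doubly activated (allylic and propargylic) carbinol and leaves the tertiary lactol, the chloride and the silyl ether alone, removing the C3 stereocentre.

**Step 12**
Reactants: 23 chloromethyl lactol ynone
Product: 26 (7R,8R,8aS)-5-chloro-7,8-dihydroxy-3-[(1E,3E,5R,6S)-6-hydroxy-3,5-dimethylhepta-1,3-dien-1-yl]-7-methyl-1,7,8,8a-tetrahydro-6H-isochromen-6-one, via ring-A chloroenone 24 (not isolated), via protected bicycle 25 (not isolated)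
Conditions: Cs2CO3 (1.5 equiv), MeCN, 0 °C to rt; then CF3CO2H–H2O (4:1), same flask, 0 °C to rt
Reagents that add atoms: none
Why: Proposed new method: carbonate opens the lactol to the δ-hydroxy chloromethyl ketone, whose only enolisable carbon C5 (C7 is quaternary) adds 6-exo-dig to the ynone β-carbon C4a and closes ring A. O-attack is reversible, whereas the C-adduct is drained as a stabilised vinylogous β-diketonate. On acidification the liberated C1-OH adds to the C3 ketone and loses water to give the push–pull dienol ether (ring B), and the same aqueous acid removes the acetonide and the TES group. No stereocentre is made or touched. The closest known reaction types are intramolecular Michael (Conia-ene-like) carbocyclisation of ketone enolates onto ynones and acid cyclodehydration of δ-hydroxy-1,3-dicarbonyl compounds to dihydropyranones.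

**Compound list**
1 | (S)-2-vinyloxirane | C=C[C@H]1CO1 | starting material
2 | (trimethylsilyl)acetylene | C#C[Si](C)(C)C | starting material
3 | diethyl[(trimethylsilyl)ethynyl]alane | CC[Al](CC)C#C[Si](C)(C)C | intermediate
4 | (S)-2-[(trimethylsilyl)ethynyl]but-3-en-1-ol | C=C[C@H](CO)C#C[Si](C)(C)C | intermediate
5 | methacryloyl chloride | C=C(C)C(=O)Cl | starting material
6 | (2S)-2-[(trimethylsilyl)ethynyl]but-3-en-1-yl 2-methylprop-2-enoate | C=C[C@H](COC(=O)C(C)=C)C#C[Si](C)(C)C | intermediate
7 | (5S)-3-methyl-5-[(trimethylsilyl)ethynyl]-5,6-dihydro-2H-pyran-2-one | CC1=C[C@@H](C#C[Si](C)(C)C)COC1=O | intermediate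
8 | (3R,4R,5S)-3,4-dihydroxy-3-methyl-5-[(trimethylsilyl)ethynyl]oxan-2-one | O=C1[C@](C)(O)[C@H](O)[C@@H](C#C[Si](C)(C)C)CO1 | intermediate
9 | (3aR,7S,7aR)-2,2,3a-trimethyl-7-[(trimethylsilyl)ethynyl]tetrahydro-4H-[1,3]dioxolo[4,5-c]pyran-4-one (acetonide of 8) | O=C1[C@]2(C)OC(C)(C)O[C@@H]2[C@@H](C#C[Si](C)(C)C)CO1 | intermediate
10 | acetaldehyde | CC=O | starting material
11 | trans-2-butene | C/C=C/C | starting material
12 | (E)-crotyldiisopinocampheylborane, Ipc from (−)-α-pinene | C/C=C/CB([C@H]1C[C@H]2C[C@@H]([C@@H]1C)C2(C)C)[C@H]1C[C@H]2C[C@@H]([C@@H]1C)C2(C)C | intermediate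
13 | diisopinocampheylborinate of 14 | C=C[C@@H](C)[C@H](C)OB([C@H]1C[C@H]2C[C@@H]([C@@H]1C)C2(C)C)[C@H]1C[C@H]2C[C@@H]([C@@H]1C)C2(C)C | intermediate
14 | (2S,3R)-3-methylpent-4-en-2-ol | C=C[C@@H](C)[C@H](C)O | intermediate
15 | triethyl{[(2S,3R)-3-methylpent-4-en-2-yl]oxy}silane | C=C[C@@H](C)[C@H](C)O[Si](CC)(CC)CC | intermediate
16 | methacrolein | C=C(C)C=O | starting material
17 | (2E,4R,5S)-2,4-dimethyl-5-(triethylsilyloxy)hex-2-enal | O=C/C(C)=C/[C@@H](C)[C@H](C)O[Si](CC)(CC)CC | intermediate
18 | (triphenylphosphoranylidene)acetaldehyde | O=CC=P(c1ccccc1)(c1ccccc1)c1ccccc1 | starting material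
19 | (2E,4E,6R,7S)-4,6-dimethyl-7-(triethylsilyloxy)octa-2,4-dienal | O=C/C=C/C(C)=C/[C@@H](C)[C@H](C)O[Si](CC)(CC)CC | intermediate
20 | chloroiodomethane | ClCI | starting material
21 | propargylic TMS ether lactone (lactone acetonide whose alkyne carries CH(OSiMe3)-dienyl; C3 epimers) | O=C1[C@]2(C)OC(C)(C)O[C@@H]2[C@@H](C#CC(O[Si](C)(C)C)/C=C/C(C)=C/[C@@H](C)[C@H](C)O[Si](CC)(CC)CC)CO1 | intermediate
22 | chloromethyl lactol with free C3 carbinol (anomers, C3 epimers) | OC1(CCl)[C@]2(C)OC(C)(C)O[C@@H]2[C@@H](C#CC(O)/C=C/C(C)=C/[C@@H](C)[C@H](C)O[Si](CC)(CC)CC)CO1 | intermediate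
23 | chloromethyl lactol ynone (anomers) | OC1(CCl)[C@]2(C)OC(C)(C)O[C@@H]2[C@@H](C#CC(=O)/C=C/C(C)=C/[C@@H](C)[C@H](C)O[Si](CC)(CC)CC)CO1 | intermediate
24 | ring-A chloroenone: 2-chlorocyclohex-2-enone with C4H2–C3(=O)-dienyl on C4a, CH2OH on C8a, 7,8-acetonide (held in the flask as its caesium enolate) | O=C(CC1=C(Cl)C(=O)[C@]2(C)OC(C)(C)O[C@@H]2[C@@H]1CO)/C=C/C(C)=C/[C@@H](C)[C@H](C)O[Si](CC)(CC)CC | intermediate
25 | 7,8-O-isopropylidene-6'-O-triethylsilyl derivative of the target | CC(/C=C/C1=CC2=C(Cl)C(=O)[C@]3(C)OC(C)(C)O[C@@H]3[C@@H]2CO1)=C\[C@@H](C)[C@H](C)O[Si](CC)(CC)CC | intermediate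
26 | CNP0536300.1, (7R,8R,8aS)-5-chloro-7,8-dihydroxy-3-[(1E,3E,5R,6S)-6-hydroxy-3,5-dimethylhepta-1,3-dien-1-yl]-7-methyl-1,7,8,8a-tetrahydro-6H-isochromen-6-one | CC(/C=C/C1=CC2=C(Cl)C(=O)[C@](C)(O)[C@H](O)[C@@H]2CO1)=C\[C@@H](C)[C@H](C)O | target

**Step count**
Total step count: 12.
Longest linear sequence: 8 (steps 1–5, then 10–12).

**Steps most likely to fail**

Step 12. The base stage can go wrong in three ways:
- the lactolate oxygen can displace the neighbouring chloride to give an epoxy ether;
- the enolate oxygen can cyclise instead of C5;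
- C8a can epimerise or lose a β-oxygen.

The fallback avoids all anions and sets out from 23. TMSOTf and Et3N trap the open chain as the bis-silylated chloro enol ether F1. (Ph3P)AuNTf2 (monovalent gold, 5 mol %) in moist CH2Cl2 then performs a 6-exo-dig silyl enol ether–alkyne carbocyclisation. A brief dilute-acid wash removes the remaining silyl group, and the sequence returns to the route at 24. From there the acid stage of step 12 closes ring B and deprotects.

Step 10. The carbenoid may decompose faster than it attacks the hindered lactone. The fallback moves the chlorine to the end and sets out from 21, now isolated.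
- MeLi at −78 °C, then dilute acid, gives the methyl lactol F2.
- MnO2 gives the methyl lactol ynone F3.
- KOt-Bu in THF, followed by PPTS, closes both rings to the 5-deschloro protected bicycle F4.
- N-chlorosuccinimide in MeCN chlorinates the nucleophilic C5 of the dienol ether, as azaphilone cores do, and the route is rejoined at 25.

Step 1. Attack at the terminal epoxide carbon, SN2' attack, or partial ionisation with loss of enantiopurity would spoil C8a. The fallback builds the same centre by catalytic enantioselective allylic substitution and sets out from 3.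
- cis-2-Butene-1,4-diol is monosilylated to (Z)-4-[(tert-butyldimethylsilyl)oxy]but-2-en-1-ol F5.
- F5 is converted with ClP(O)(OEt)2 into the allylic phosphate F6.
- CuCl2·2H2O (divalent copper precatalyst, 5 mol %) with a chiral sulfonate-bearing imidazolinium carbene precursor delivers the alkynyl group of 3 in SN2' fashion, giving the TBS ether of the enynol F7.
- PPTS in MeOH frees the primary alcohol, and the route is rejoined at 4.

**Further compounds**
F1 | step 12 | open-chain bis-TMS derivative of 23 (C5=C6 chloro silyl enol ether as E/Z mixture, C1-OTMS) | ClC=C(O[Si](C)(C)C)[C@]1(C)OC(C)(C)O[C@@H]1[C@H](CO[Si](C)(C)C)C#CC(=O)/C=C/C(C)=C/[C@@H](C)[C@H](C)O[Si](CC)(CC)CC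
F2 | step 10 | methyl lactol, des-chloro analogue of 22 (anomers, C3 epimers) | OC1(C)[C@]2(C)OC(C)(C)O[C@@H]2[C@@H](C#CC(O)/C=C/C(C)=C/[C@@H](C)[C@H](C)O[Si](CC)(CC)CC)CO1
F3 | step 10 | methyl lactol ynone, des-chloro analogue of 23 | OC1(C)[C@]2(C)OC(C)(C)O[C@@H]2[C@@H](C#CC(=O)/C=C/C(C)=C/[C@@H](C)[C@H](C)O[Si](CC)(CC)CC)CO1
F4 | step 10 | 5-deschloro analogue of 25 | CC(/C=C/C1=CC2=CC(=O)[C@]3(C)OC(C)(C)O[C@@H]3[C@@H]2CO1)=C\[C@@H](C)[C@H](C)O[Si](CC)(CC)CC
F5 | step 1 | (Z)-4-[(tert-butyldimethylsilyl)oxy]but-2-en-1-ol | OC/C=C\CO[Si](C)(C)C(C)(C)C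
F6 | step 1 | (Z)-4-[(tert-butyldimethylsilyl)oxy]but-2-en-1-yl diethyl phosphate | CCOP(=O)(OCC)OC/C=C\CO[Si](C)(C)C(C)(C)C
F7 | step 1 | TBS ether of 4, (S)-configured | C=C[C@H](CO[Si](C)(C)C(C)(C)C)C#C[Si](C)(C)C
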